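**Plan**
- Retrosynthesis: after removal of the MOM, silyl and O-methyl groups, the furanone is opened at the lactone bond O1–C2 and the acyl carbon is rejoined to C5, which contracts the ring to a 4-hydroxycyclobutenone. This is cut at C4–CH2Ar (benzylic Grignard reagent) and at C2–aryl (aryllithium plus dimethyl squarate).
- Enabling feature: the furan-2(5H)-one ring (O1, C2 carbonyl, C3 aryl, C4 oxygen, C5 benzylidene) is a cyclobutenone with one oxygen inserted between its ketone carbon and its carbinol carbon; aryl, methoxy and arylmethyl carbinol sit on three consecutive ring carbons.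
- Forward: fragment 1, the (R)-dihydrobenzofuranylmethyl chloride, comes from methyl 4-hydroxybenzoate (steps 1–7; the dihydrofuran ring closes in step 4). Fragment 2, the aryl methoxy cyclobutenedione, comes from 2,5-dibromohydroquinone and dimethyl squarate (steps 8–10).
- The fragments are joined by Grignard addition (step 11); Pb(OAc)4 (tetravalent lead) then expands the four-membered ring to the butenolide with its benzylidene (step 12); O-demethylation and acid unmasking finish the route (steps 13–14).
- Stereochemistry: the only stereocentre (C2 of the dihydrobenzofuran, R) comes from a Shi epoxidation of the prenyl group to the (S)-epoxide and its invertive 5-exo opening by the phenoxide. The Z alkene is the thermodynamic isomer.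

Key step: step 12

Assumption: the L-fructose-derived enantiomer of the Shi ketone (prepared from L-sorbose) is taken as an available catalyst. By the spiro transition-state model the D-fructose ketone gives the (R)-epoxide of a prenyl group, so the L-series ketone is needed for the (S)-epoxide.
Remark: the cyclobutenone carbinol centre made in step 11 is destroyed in step 12, so that compound is carried as a mixture of two epimers.

**Step 1**
Reactants: 1 methyl 4-hydroxybenzoate; 2 prenyl bromide (1-bromo-3-methylbut-2-ene)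
Product: 4 methyl 4-hydroxy-3-(3-methylbut-2-en-1-yl)benzoate, via sodium phenolate 3 (not isolated)
Conditions: NaH, toluene, 0 °C → rt; then 2, rt
Reagents that add atoms: none
Why: Phenoxide C-alkylation: the tight sodium phenoxide ion pair in a non-polar solvent should be attacked by the allylic bromide (SN2 at its primary carbon) through the ortho carbon, the para position being blocked by the ester, and the O-prenyl ether and dialkylated material that accompany 4 are removed by chromatography.

**Step 2**
Reactants: 4 methyl 4-hydroxy-3-(3-methylbut-2-en-1-yl)benzoate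
Product: 5 methyl 4-[(tert-butyldimethylsilyl)oxy]-3-(3-methylbut-2-en-1-yl)benzoate
Conditions: TBSCl, imidazole, DMF, rt
Reagents that add atoms: tert-butyldimethylsilyl chloride, CC(C)(C)[Si](C)(C)Cl
Why: Imidazole-promoted silylation of a phenol, which keeps the phenoxide from being oxidised by the dioxirane and postpones ring closure until the epoxide is in place.

**Step 3**
Reactants: 5 methyl 4-[(tert-butyldimethylsilyl)oxy]-3-(3-methylbut-2-en-1-yl)benzoate
Product: 6 methyl 4-[(tert-butyldimethylsilyl)oxy]-3-{[(2S)-3,3-dimethyloxiran-2-yl]methyl}benzoate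
Conditions: L-fructose-derived Shi ketone (30 mol %), KHSO5 (as 2KHSO5·KHSO4·K2SO4), K2CO3, Bu4NHSO4, Na2B4O7 buffer, MeCN–CH2(OMe)2–H2O, 0 °C
Reagents that add atoms: potassium peroxymonosulfate, [K+].[O-]S(=O)(=O)OO
Why: Shi asymmetric epoxidation: the chiral dioxirane formed from the ketone and KHSO5 transfers oxygen through a spiro transition state to one face of the electron-rich trisubstituted alkene, the L-series ketone giving the (S) configuration at the CH carbon, while the ester-deactivated arene is left alone.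

**Step 4**
Reactants: 6 methyl 4-[(tert-butyldimethylsilyl)oxy]-3-{[(2S)-3,3-dimethyloxiran-2-yl]methyl}benzoate
Product: 8 methyl (2R)-2-(2-hydroxypropan-2-yl)-2,3-dihydro-1-benzofuran-5-carboxylate, via phenol epoxide 7 (not isolated)
Conditions: K2CO3, MeOH, rt → 40 °C
Reagents that add atoms: none
Why: Base methanolysis of the aryl silyl ether frees the phenoxide, which opens the epoxide intramolecularly at the less hindered secondary carbon (5-exo-tet, SN2 with inversion, S to R) instead of the tertiary carbon (6-endo), so the dihydrofuran ring and the tertiary carbinol appear together and the configuration of C2 is set here.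

**Step 5**
Reactants: 8 methyl (2R)-2-(2-hydroxypropan-2-yl)-2,3-dihydro-1-benzofuran-5-carboxylate
Product: 9 methyl (2R)-2-{2-[(triethylsilyl)oxy]propan-2-yl}-2,3-dihydro-1-benzofuran-5-carboxylate
Conditions: Et3SiOTf, 2,6-lutidine, CH2Cl2, −78 → 0 °C
Reagents that add atoms: triethylsilyl trifluoromethanesulfonate, CC[Si](CC)(CC)OS(=O)(=O)C(F)(F)F
Why: Silylation of a hindered tertiary alcohol with the silyl triflate; the ether keeps the alcohol from quenching the Grignard reagent of step 11 and from binding tetravalent lead in step 12, where β-scission to acetone would threaten.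

**Step 6**
Reactants: 9 methyl (2R)-2-{2-[(triethylsilyl)oxy]propan-2-yl}-2,3-dihydro-1-benzofuran-5-carboxylate
Product: 10 [(2R)-2-{2-[(triethylsilyl)oxy]propan-2-yl}-2,3-dihydro-1-benzofuran-5-yl]methanol
Conditions: LiAlH4, THF, 0 °C; then H2O, aq. NaOH
Reagents that add atoms: none
Why: Hydride reduction of an aryl ester to the benzylic alcohol; silyl ether, aryl ether and stereocentre are not touched.

**Step 7**
Reactants: 10 [(2R)-2-{2-[(triethylsilyl)oxy]propan-2-yl}-2,3-dihydro-1-benzofuran-5-yl]methanol
Product: 12 (2R)-5-(chloromethyl)-2-{2-[(triethylsilyl)oxy]propan-2-yl}-2,3-dihydro-1-benzofuran, via benzylic mesylate 11 (not isolated)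
Conditions: MsCl, Et3N, CH2Cl2, 0 °C → rt
Reagents that add atoms: methanesulfonyl chloride, CS(=O)(=O)Cl
Why: Sulfonylation followed by in situ nucleophilic substitution of the electron-rich benzylic mesylate by the chloride of the ammonium salt gives the chloride under basic conditions that spare the silyl ether; the chloride is preferred over the bromide for magnesium insertion with little Wurtz coupling.

**Step 8**
Reactants: 13 2,5-dibromohydroquinone (2,5-dibromobenzene-1,4-diol)
Product: 14 1,4-dibromo-2,5-bis(methoxymethoxy)benzene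
Conditions: MOMCl, i-Pr2NEt, CH2Cl2, 0 °C → rt
Reagents that add atoms: chloromethyl methyl ether, COCCl
Why: Base-mediated O-alkylation of both phenols with the chloromethyl ether (acetal formation); the MOM groups tolerate the organolithium, Grignard, Pb(OAc)4 and LiCl steps and come off with mild acid.

**Step 9**
Reactants: 14 1,4-dibromo-2,5-bis(methoxymethoxy)benzene; 2 prenyl bromide
Product: 17 1-bromo-2,5-bis(methoxymethoxy)-4-(3-methylbut-2-en-1-yl)benzene, via aryllithium 15 (not isolated), via arylcopper 16 (not isolated)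
Conditions: n-BuLi (1.0 equiv), THF, −78 °C; CuBr·SMe2 (1.0 equiv), −78 → −40 °C; 2, −78 °C → rt
Reagents that add atoms: none
Why: Bromine–lithium exchange should stop after one bromine at −78 °C, and transmetalation to the monovalent arylcopper followed by SN2 allylation at the primary carbon of 2 should give the linear prenyl arene with the second bromide intact.

**Step 10**
Reactants: 17 1-bromo-2,5-bis(methoxymethoxy)-4-(3-methylbut-2-en-1-yl)benzene; 18 dimethyl squarate (3,4-dimethoxycyclobut-3-ene-1,2-dione)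
Product: 22 3-[2,5-bis(methoxymethoxy)-4-(3-methylbut-2-en-1-yl)phenyl]-4-methoxycyclobut-3-ene-1,2-dione, via aryllithium 19 (not isolated), via lithium alkoxide adduct 20 (not isolated), via trifluoroacetate 21 (not isolated)
Conditions: n-BuLi, THF, −78 °C; cannulated into 18, THF, −78 °C; (CF3CO)2O, −78 °C; aq. NH4Cl, → rt
Reagents that add atoms: water, O
Why: Bromine–lithium exchange, 1,2-addition of the aryllithium to one squarate carbonyl (inverse addition limits double addition), then O-trifluoroacetylation and hydrolytic 1,3-carbonyl transposition with loss of methanol on work-up, the standard squarate route to 3-aryl-4-alkoxycyclobutenediones, under conditions mild enough for the MOM ethers.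

**Step 11**
Reactants: 12 (2R)-5-(chloromethyl)-2-{2-[(triethylsilyl)oxy]propan-2-yl}-2,3-dihydro-1-benzofuran; 22 3-[2,5-bis(methoxymethoxy)-4-(3-methylbut-2-en-1-yl)phenyl]-4-methoxycyclobut-3-ene-1,2-dione
Product: 25 2-[2,5-bis(methoxymethoxy)-4-(3-methylbut-2-en-1-yl)phenyl]-4-hydroxy-3-methoxy-4-{[(2R)-2-{2-[(triethylsilyl)oxy]propan-2-yl}-2,3-dihydro-1-benzofuran-5-yl]methyl}cyclobut-2-en-1-one (both C4 epimers), via benzylic Grignard reagent 23 (not isolated), via chloromagnesium alkoxide 24 (not isolated)
Conditions: Mg turnings, THF, 0 °C (slow addition of 12); then 22, THF, −78 °C; aq. NH4Cl, −78 °C → rt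
Reagents that add atoms: none
Why: Grignard 1,2-addition: the benzylic magnesium chloride should attack C1, the carbonyl next to the methoxy-bearing carbon, because C2 is deactivated as a vinylogous ester carbonyl; the new carbinol centre forms without control, which is harmless since step 12 destroys it, and 25 is kept away from acid (it would lose methanol to a cyclobutenedione) and used at once.

**Step 12**
Reactants: 25 2-[2,5-bis(methoxymethoxy)-4-(3-methylbut-2-en-1-yl)phenyl]-4-hydroxy-3-methoxy-4-{[(2R)-2-{2-[(triethylsilyl)oxy]propan-2-yl}-2,3-dihydro-1-benzofuran-5-yl]methyl}cyclobut-2-en-1-one (both C4 epimers)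
Product: 28 (5Z)-3-[2,5-bis(methoxymethoxy)-4-(3-methylbut-2-en-1-yl)phenyl]-4-methoxy-5-{[(2R)-2-{2-[(triethylsilyl)oxy]propan-2-yl}-2,3-dihydro-1-benzofuran-5-yl]methylidene}furan-2(5H)-one, via tetravalent-lead alkoxide 26 (not isolated), via 5-acetoxybutenolide 27 (not isolated)
Conditions: Pb(OAc)4 (1.3 equiv), toluene, rt; then DBU (3 equiv), rt
Reagents that add atoms: none
Why: Ligand exchange at the only free hydroxyl gives the tetravalent-lead alkoxide 26, whose O–Pb bond breaks with β-scission of the strained bond between the carbinol carbon and the ring ketone; this releases the cyclobutene strain and leaves an acyl radical or acylium ion instead of a vinyl species, while the lead ends as Pb(OAc)2. The newly formed ketone oxygen then closes on the acyl carbon (O1–C2 bond, 5-exo-dig closure onto the acylium centre) and gives the five-membered lactone as a C5 oxocarbenium ion stabilised by the ring oxygen and the 4-methoxy group. This ion either loses a benzylic proton at once or is trapped by acetate as 27, from which DBU removes acetic acid, so both branches end in the exocyclic alkene. The closest known reaction is the Pb(OAc)4 ring expansion of squarate-derived 4-hydroxycyclobut-2-enones to 5-acetoxy- and 5-ylidene-furan-2(5H)-ones. No stereocentre is created (the carbinol centre of 25 is destroyed, so both epimers converge), and the Z geometry is the thermodynamic one because the E isomer would press the benzofuran ring against the C4 methoxy group. The step needs chemoselectivity for the cyclobutenol over the prenyl alkene and the electron-rich arenes, which rests on fast alkoxide exchange and strain-driven fragmentation at room temperature and on the silyl cap that keeps the other tertiary alcohol away from the lead.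

**Step 13**
Reactants: 28 (5Z)-3-[2,5-bis(methoxymethoxy)-4-(3-methylbut-2-en-1-yl)phenyl]-4-methoxy-5-{[(2R)-2-{2-[(triethylsilyl)oxy]propan-2-yl}-2,3-dihydro-1-benzofuran-5-yl]methylidene}furan-2(5H)-one
Product: 30 (5Z)-3-[2,5-bis(methoxymethoxy)-4-(3-methylbut-2-en-1-yl)phenyl]-4-hydroxy-5-{[(2R)-2-{2-[(triethylsilyl)oxy]propan-2-yl}-2,3-dihydro-1-benzofuran-5-yl]methylidene}furan-2(5H)-one, via lithium tetronate 29 (not isolated)
Conditions: LiCl, DMF, 90 °C; then cold 0.5 M HCl to pH 3
Reagents that add atoms: none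
Why: Nucleophilic O-demethylation (SN2 attack of chloride on the methyl group of a vinylogous methyl carbonate, the tetronate anion being a good leaving group) under neutral conditions that should leave MOM ethers, silyl ether, prenyl group and alkene geometry alone.

**Step 14**
Reactants: 30 (5Z)-3-[2,5-bis(methoxymethoxy)-4-(3-methylbut-2-en-1-yl)phenyl]-4-hydroxy-5-{[(2R)-2-{2-[(triethylsilyl)oxy]propan-2-yl}-2,3-dihydro-1-benzofuran-5-yl]methylidene}furan-2(5H)-one
Product: 31 (5Z)-3-[2,5-dihydroxy-4-(3-methylbut-2-en-1-yl)phenyl]-4-hydroxy-5-{[(2R)-2-(2-hydroxypropan-2-yl)-2,3-dihydro-1-benzofuran-5-yl]methylidene}furan-2(5H)-one (CNP0601419.1)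
Conditions: 1 M HCl in MeOH, rt, argon
Reagents that add atoms: none
Why: Acid-catalysed acetal exchange of both MOM ethers and solvolysis of the tertiary silyl ether in methanol; dilute acid at room temperature under argon is chosen to keep the prenyl group from cyclising onto the neighbouring phenol and the hydroquinone from oxidising, and the stereocentre is not involved.

**Compound list**
1 | methyl 4-hydroxybenzoate | COC(=O)c1ccc(O)cc1 | starting material
2 | prenyl bromide (1-bromo-3-methylbut-2-ene) | CC(C)=CCBr | starting material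
3 | sodium 4-(methoxycarbonyl)phenolate (not isolated) | COC(=O)c1ccc([O-])cc1.[Na+] | intermediate
4 | methyl 4-hydroxy-3-(3-methylbut-2-en-1-yl)benzoate | COC(=O)c1ccc(O)c(CC=C(C)C)c1 | intermediate
5 | methyl 4-[(tert-butyldimethylsilyl)oxy]-3-(3-methylbut-2-en-1-yl)benzoate | COC(=O)c1ccc(O[Si](C)(C)C(C)(C)C)c(CC=C(C)C)c1 | intermediate
6 | methyl 4-[(tert-butyldimethylsilyl)oxy]-3-{[(2S)-3,3-dimethyloxiran-2-yl]methyl}benzoate | COC(=O)c1ccc(O[Si](C)(C)C(C)(C)C)c(C[C@@H]2OC2(C)C)c1 | intermediate
7 | methyl 3-{[(2S)-3,3-dimethyloxiran-2-yl]methyl}-4-hydroxybenzoate (not isolated; present as its phenoxide) | COC(=O)c1ccc(O)c(C[C@@H]2OC2(C)C)c1 | intermediate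
8 | methyl (2R)-2-(2-hydroxypropan-2-yl)-2,3-dihydro-1-benzofuran-5-carboxylate | COC(=O)c1ccc2c(c1)C[C@H](C(C)(C)O)O2 | intermediate
9 | methyl (2R)-2-{2-[(triethylsilyl)oxy]propan-2-yl}-2,3-dihydro-1-benzofuran-5-carboxylate | COC(=O)c1ccc2c(c1)C[C@H](C(C)(C)O[Si](CC)(CC)CC)O2 | intermediate
10 | [(2R)-2-{2-[(triethylsilyl)oxy]propan-2-yl}-2,3-dihydro-1-benzofuran-5-yl]methanol | OCc1ccc2c(c1)C[C@H](C(C)(C)O[Si](CC)(CC)CC)O2 | intermediate
11 | methanesulfonate of 10 (not isolated) | CS(=O)(=O)OCc1ccc2c(c1)C[C@H](C(C)(C)O[Si](CC)(CC)CC)O2 | intermediate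
12 | (2R)-5-(chloromethyl)-2-{2-[(triethylsilyl)oxy]propan-2-yl}-2,3-dihydro-1-benzofuran | ClCc1ccc2c(c1)C[C@H](C(C)(C)O[Si](CC)(CC)CC)O2 | intermediate
13 | 2,5-dibromohydroquinone | Oc1cc(Br)c(O)cc1Br | starting material
14 | 1,4-dibromo-2,5-bis(methoxymethoxy)benzene | COCOc1cc(Br)c(OCOC)cc1Br | intermediate
15 | [4-bromo-2,5-bis(methoxymethoxy)phenyl]lithium (not isolated) | COCOc1cc(Br)c(OCOC)cc1[Li] | intermediate
16 | [4-bromo-2,5-bis(methoxymethoxy)phenyl]copper (not isolated) | COCOc1cc(Br)c(OCOC)cc1[Cu] | intermediate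
17 | 1-bromo-2,5-bis(methoxymethoxy)-4-(3-methylbut-2-en-1-yl)benzene | CC(C)=CCc1cc(OCOC)c(Br)cc1OCOC | intermediate
18 | dimethyl squarate | COC1=C(OC)C(=O)C1=O | starting material
19 | [2,5-bis(methoxymethoxy)-4-(3-methylbut-2-en-1-yl)phenyl]lithium (not isolated) | CC(C)=CCc1cc(OCOC)c([Li])cc1OCOC | intermediate
20 | lithium 1-[2,5-bis(methoxymethoxy)-4-(3-methylbut-2-en-1-yl)phenyl]-2,3-dimethoxy-4-oxocyclobut-2-en-1-olate (not isolated) | CC(C)=CCc1cc(OCOC)c(C2([O-])C(OC)=C(OC)C2=O)cc1OCOC.[Li+] | intermediate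
21 | 1-[2,5-bis(methoxymethoxy)-4-(3-methylbut-2-en-1-yl)phenyl]-2,3-dimethoxy-4-oxocyclobut-2-en-1-yl trifluoroacetate (not isolated) | CC(C)=CCc1cc(OCOC)c(C2(OC(=O)C(F)(F)F)C(OC)=C(OC)C2=O)cc1OCOC | intermediate
22 | 3-[2,5-bis(methoxymethoxy)-4-(3-methylbut-2-en-1-yl)phenyl]-4-methoxycyclobut-3-ene-1,2-dione | CC(C)=CCc1cc(OCOC)c(C2=C(OC)C(=O)C2=O)cc1OCOC | intermediate
23 | {[(2R)-2-{2-[(triethylsilyl)oxy]propan-2-yl}-2,3-dihydro-1-benzofuran-5-yl]methyl}magnesium chloride (not isolated) | Cl[Mg]Cc1ccc2c(c1)C[C@H](C(C)(C)O[Si](CC)(CC)CC)O2 | intermediate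
24 | chloromagnesium alkoxide of 25 (not isolated) | CC(C)=CCc1cc(OCOC)c(C2=C(OC)C(O[Mg]Cl)(Cc3ccc4c(c3)C[C@H](C(C)(C)O[Si](CC)(CC)CC)O4)C2=O)cc1OCOC | intermediate
25 | 2-[2,5-bis(methoxymethoxy)-4-(3-methylbut-2-en-1-yl)phenyl]-4-hydroxy-3-methoxy-4-{[(2R)-2-{2-[(triethylsilyl)oxy]propan-2-yl}-2,3-dihydro-1-benzofuran-5-yl]methyl}cyclobut-2-en-1-one (both C4 epimers) | CC(C)=CCc1cc(OCOC)c(C2=C(OC)C(O)(Cc3ccc4c(c3)C[C@H](C(C)(C)O[Si](CC)(CC)CC)O4)C2=O)cc1OCOC | intermediate
26 | triacetoxyplumbyl ether of 25, the tetravalent-lead alkoxide (not isolated) | CC(C)=CCc1cc(OCOC)c(C2=C(OC)C(O[Pb](OC(C)=O)(OC(C)=O)OC(C)=O)(Cc3ccc4c(c3)C[C@H](C(C)(C)O[Si](CC)(CC)CC)O4)C2=O)cc1OCOC | intermediate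
27 | 5-acetoxy-3-[2,5-bis(methoxymethoxy)-4-(3-methylbut-2-en-1-yl)phenyl]-4-methoxy-5-{[(2R)-2-{2-[(triethylsilyl)oxy]propan-2-yl}-2,3-dihydro-1-benzofuran-5-yl]methyl}furan-2(5H)-one (both C5 epimers; not isolated) | CC(C)=CCc1cc(OCOC)c(C2=C(OC)C(OC(C)=O)(Cc3ccc4c(c3)C[C@H](C(C)(C)O[Si](CC)(CC)CC)O4)OC2=O)cc1OCOC | intermediate
28 | (5Z)-3-[2,5-bis(methoxymethoxy)-4-(3-methylbut-2-en-1-yl)phenyl]-4-methoxy-5-{[(2R)-2-{2-[(triethylsilyl)oxy]propan-2-yl}-2,3-dihydro-1-benzofuran-5-yl]methylidene}furan-2(5H)-one | CC(C)=CCc1cc(OCOC)c(C2=C(OC)/C(=C/c3ccc4c(c3)C[C@H](C(C)(C)O[Si](CC)(CC)CC)O4)OC2=O)cc1OCOC | intermediate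
29 | lithium salt (tetronate) of 30 (not isolated) | CC(C)=CCc1cc(OCOC)c(C2=C([O-])/C(=C/c3ccc4c(c3)C[C@H](C(C)(C)O[Si](CC)(CC)CC)O4)OC2=O)cc1OCOC.[Li+] | intermediate
30 | (5Z)-3-[2,5-bis(methoxymethoxy)-4-(3-methylbut-2-en-1-yl)phenyl]-4-hydroxy-5-{[(2R)-2-{2-[(triethylsilyl)oxy]propan-2-yl}-2,3-dihydro-1-benzofuran-5-yl]methylidene}furan-2(5H)-one | CC(C)=CCc1cc(OCOC)c(C2=C(O)/C(=C/c3ccc4c(c3)C[C@H](C(C)(C)O[Si](CC)(CC)CC)O4)OC2=O)cc1OCOC | intermediate
31 | (5Z)-3-[2,5-dihydroxy-4-(3-methylbut-2-en-1-yl)phenyl]-4-hydroxy-5-{[(2R)-2-(2-hydroxypropan-2-yl)-2,3-dihydro-1-benzofuran-5-yl]methylidene}furan-2(5H)-one | CC(C)=CCc1cc(O)c(C2=C(O)/C(=C/c3ccc4c(c3)C[C@H](C(C)(C)O)O4)OC2=O)cc1O | target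

**Step count**
Total: 14 steps. Longest linear sequence: 11 steps (steps 1–7, then 11–14); the second branch is steps 8–10.

**Steps most likely to fail**

Step 12. The lead reagent may oxidise the prenyl double bond or the dialkoxyarene before the hindered alkoxide fragments, the acid-labile carbinol may lose methanol instead, or elimination may stop at an E/Z mixture. The fallback sets out from 25 and avoids the oxidant in the ring-forming event. Heating 25 in toluene or xylene (110–140 °C) should open the cyclobutenone to a hydroxy vinylketene that lactonises, giving the 5-(arylmethyl)-4-methoxyfuran-2(5H)-one F1 (the known thermal cyclobutenone-to-butenolide rearrangement; the same O1–C2 bond is formed). Deprotonation at C5 with LiN(i-Pr)2 in THF at −78 °C gives the lithium dienolate F2, which PhSeBr should selenate at C5 to the selenide F3. H2O2 with pyridine at 0 °C gives the selenoxide F4, whose syn elimination can only use the benzylic hydrogens and delivers 28; a trace of I2 in daylight would equilibrate any E isomer to Z. The fallback rejoins the route at 28.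

Step 11. Magnesium insertion into the electron-rich benzylic chloride may be overtaken by Wurtz homocoupling, and the benzylic Grignard reagent may react through its ortho ring carbon or add twice. The fallback sets out from 12 and makes a halide-free benzyllithium. Bu3SnLi (from Bu3SnH and LiN(i-Pr)2, THF, −78 °C) displaces the chloride to give the benzylstannane F5, which is stable and can be purified. Tin–lithium exchange with n-BuLi in THF at −78 °C gives the benzyllithium F6, which adds to 22 at −78 °C in the organolithium mode normal for squarate chemistry to give the lithium alkoxide F7; aq. NH4Cl then gives 25, where the route is rejoined.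

Step 14. Protic acid may add the ortho phenol across the prenyl double bond (chroman formation), ionise the tertiary carbinol, or leave the free hydroquinone long enough in solution to be oxidised by air. The fallback sets out from 30 and unmasks in two orthogonal stages without Brønsted acid. ZnBr2 with n-PrSH in CH2Cl2 at 0 °C transfers both MOM acetals to the thiol within minutes and should give the hydroquinone F8 with the triethylsilyl ether still in place. HF·pyridine buffered with pyridine in THF at 0 °C then removes the silyl group and gives 31.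

**Further compounds**
F1 | step 12 | 3-[2,5-bis(methoxymethoxy)-4-(3-methylbut-2-en-1-yl)phenyl]-4-methoxy-5-{[(2R)-2-{2-[(triethylsilyl)oxy]propan-2-yl}-2,3-dihydro-1-benzofuran-5-yl]methyl}furan-2(5H)-one | CC(C)=CCc1cc(OCOC)c(C2=C(OC)C(Cc3ccc4c(c3)C[C@H](C(C)(C)O[Si](CC)(CC)CC)O4)OC2=O)cc1OCOC
F2 | step 12 | lithium dienolate of F1 (2-lithiooxyfuran) | CC(C)=CCc1cc(OCOC)c(C2=C(O[Li])OC(Cc3ccc4c(c3)C[C@H](C(C)(C)O[Si](CC)(CC)CC)O4)=C2OC)cc1OCOC
F3 | step 12 | 5-(phenylselanyl) derivative of F1 | CC(C)=CCc1cc(OCOC)c(C2=C(OC)C([Se]c5ccccc5)(Cc3ccc4c(c3)C[C@H](C(C)(C)O[Si](CC)(CC)CC)O4)OC2=O)cc1OCOC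
F4 | step 12 | selenoxide of F3 | CC(C)=CCc1cc(OCOC)c(C2=C(OC)C([Se](=O)c5ccccc5)(Cc3ccc4c(c3)C[C@H](C(C)(C)O[Si](CC)(CC)CC)O4)OC2=O)cc1OCOC
F5 | step 11 | tributyl{[(2R)-2-{2-[(triethylsilyl)oxy]propan-2-yl}-2,3-dihydro-1-benzofuran-5-yl]methyl}stannane | CCCC[Sn](CCCC)(CCCC)Cc1ccc2c(c1)C[C@H](C(C)(C)O[Si](CC)(CC)CC)O2
F6 | step 11 | {[(2R)-2-{2-[(triethylsilyl)oxy]propan-2-yl}-2,3-dihydro-1-benzofuran-5-yl]methyl}lithium | [Li]Cc1ccc2c(c1)C[C@H](C(C)(C)O[Si](CC)(CC)CC)O2
F7 | step 11 | lithium alkoxide of 25 | CC(C)=CCc1cc(OCOC)c(C2=C(OC)C([O-])(Cc3ccc4c(c3)C[C@H](C(C)(C)O[Si](CC)(CC)CC)O4)C2=O)cc1OCOC.[Li+]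
F8 | step 14 | (5Z)-3-[2,5-dihydroxy-4-(3-methylbut-2-en-1-yl)phenyl]-4-hydroxy-5-{[(2R)-2-{2-[(triethylsilyl)oxy]propan-2-yl}-2,3-dihydro-1-benzofuran-5-yl]methylidene}furan-2(5H)-one | CC(C)=CCc1cc(O)c(C2=C(O)/C(=C/c3ccc4c(c3)C[C@H](C(C)(C)O[Si](CC)(CC)CC)O4)OC2=O)cc1O
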